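The constants I had to weigh first were the charges and the temperature, and I asked what an error in each would cost.

| setting | east | south-east | south-west | amber | blue | violet |
|---|---|---|---|---|---|---|
| starting material | 0.033 M | 0.033 M | 0.033 M | 0.033 M | 0.033 M | 0.033 M |
| coupling partner | 1.05 equiv | 1.05 equiv | 1.05 equiv | 1.05 equiv | 1.05 equiv | 1.05 equiv |
| second substrate | 1 equiv | 4 equiv | 2 equiv | 2.00 equiv | 2.00 equiv | 2.00 equiv |
| protic impurity | 1.65 mM | 1.65 mM | 3.3 mM | 1.65 mM | 1.65 mM | 1.65 mM |
| temperature | 105 °C | 118 °C | 105 °C |  | 110 °C | 125 °C |
| remark | run made earlier | run made earlier | run made earlier | at 110 °C until 1.5 min, from then on at 125 °C |  |  |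
| time |  |  |  | 5.0 min | 5.0 min | 5.0 min |

- east (time / min: target / %, starting material / %): 0.333: 11, 86; 0.500: 13, 85; 0.667: 19, 80; 1.00: 23, 71; 1.50: 26, 71; 2.50: 33, 60; 4.00: 35, 60
- south-east (time / min: target / %, starting material / %): 0.333: 9, 87; 0.500: 11, 86; 0.667: 12, 84; 1.00: 10, 85; 1.50: 11, 83; 2.50: 7, 82; 4.00: 10, 80
- south-west (time / min: target / %, starting material / %): 0.333: 13, 86; 1.00: 19, 77; 2.00: 25, 70; 3.00: 22, 68; 4.00: 22, 65

(standard deviation of a reading: 1.5 percentage points)

- which flask leads in amount of target, in percent of the starting material charged ("all alike" within 1.5 percentage points) (amber / blue / violet / all alike)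
- how much target is there at the end, in percent of the starting material charged: amber
- how much target is there at the end, in percent of the starting material charged: blue
- how much target is there at the end, in percent of the starting material charged: violet



Time cost little: the east run read 33% of target at 2.50 min and 35% at 4.00 min, with 60% of the starting material still present. The protic impurity was charged at 5.00% of the starting material, less than the 40.0% the east run consumed. The coupling partner looked like the number to know well. I supposed it was the limiting reagent, shared between starting material and second substrate.

The zero of my scale was a partner with no preference, which would give the east run, with equal substrates, half of its charge as target, 52.5%. The reading lay lower, so I defined s, the selectivity factor, as how many times faster the coupling partner takes second substrate than starting material at equal concentrations. The east reading gave s = 2.00.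

In my reckoning target then equals the partner's equivalents divided by one plus s·c(second substrate)/c(starting material), so both charges had to be right. This reckoning gave 21.0% for the south-west run, which read 22% with twice the impurity. It gave 11.7% for the south-east run, which read 10% at 118 °C. For blue I reckoned 21.0%. This reckoning holds no temperature, so I made no separate figure for amber and violet.

The forecast named blue first, with 19% for amber, 21% for blue and 12% for violet: “More second substrate clearly hurts.” Its blue figure matched mine, reached from the plateaus.

    starting material + coupling partner → target (k = 0.289 M⁻¹ s⁻¹, Ea = 60.0 kJ mol⁻¹)
    second substrate + coupling partner → second product (k = 0.580 M⁻¹ s⁻¹, Ea = 64.0 kJ mol⁻¹)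
    starting material + target → side product (k = 0.0236 M⁻¹ s⁻¹, Ea = 88.0 kJ mol⁻¹)
    starting material + protic impurity → quenched substrate (k = 0.446 M⁻¹ s⁻¹, Ea = 55.0 kJ mol⁻¹)
    (constants at 110 °C)

Blue gave 19.5%, more than amber's 15.9% and violet's 14.2%, a lead of 3.6 percentage points against the margin of 1.5 points. At the start of blue the coupling partner went 4.0 times as fast into second product as into target, and s times the charge ratio gave 4.00. With 0.630 equiv of coupling partner and blue otherwise unchanged, s gave 12.6%, and the neighbour flask gave 11.0%.

(The data are simulated on assumed constants.)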